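All runs come from a simulation with made-up constants.

The catalyst charge of Tuesday's run over that of Monday's is 0.500, and the recipes are otherwise equal, so that ratio is the zero of my scale.

| setting | Monday's | Tuesday's | Saturday's |
|---|---|---|---|
| substrate | 0.150 M | 0.150 M | 0.150 M |
| coupling partner | 0.120 M | 0.120 M | 0.0240 M |
| catalyst | 3.00 × 10⁻⁴ M | 1.50 × 10⁻⁴ M | 3.00 × 10⁻⁴ M |
| time |  |  | 3.1 h |

| run | time / h | [target] / M |
|---|---|---|
| Monday's run | 0.12 | 0.0043 |
| Monday's run | 0.21 | 0.0072 |
| Monday's run | 0.36 | 0.0127 |
| Monday's run | 0.62 | 0.0201 |
| Monday's run | 1.1 | 0.0319 |
| Monday's run | 1.8 | 0.0457 |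
| Monday's run | 3.1 | 0.0592 |
| Tuesday's run | 0.12 | 0.0019 |
| Tuesday's run | 0.21 | 0.0032 |
| Tuesday's run | 0.36 | 0.0074 |
| Tuesday's run | 0.62 | 0.0090 |
| Tuesday's run | 1.1 | 0.0166 |
| Tuesday's run | 1.8 | 0.0237 |
| Tuesday's run | 3.1 | 0.0347 |

(each reading ± 8 × 10⁻⁴ M)

1. the power of [catalyst] that the first rate follows, about the charge of the Monday's run; measure it at two percent of substrate made into target
2. target in the Saturday's run at 3.1 h, as a share of the substrate charged
3. which of these the readings show (a little impurity takes part of the catalyst at once / the catalyst wakes slowly / the product reacts on with the second partner)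

- Overall: substrate + coupling partner -> target, with catalyst as catalyst.
- Constant volume, constant temperature.
- Readings of a species count what is bound in complexes too.
- "The second partner" is coupling partner.
- An order is taken over about fifteen percent of the charge, up and down.

Tuesday's last reading is 23.1% of the substrate charge. Monday passes that share between its readings at 1.1 h and 1.8 h, and straight interpolation makes Monday's time over Tuesday's 0.401. I carry this as the clock ratio, Monday's time to a given share of target over another flask's time to that share.

It reads lower than the zero. Between these two recipes, with a rate of first power in the active catalyst, a fixed loss of catalyst holds the ratio at one lower value, while a loss of target that needs no catalyst lowers it stage by stage. But Tuesday's first reading is 2.38 times its scatter, so the early end stays open.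

For Saturday's run the partner charge over Monday's is 0.200. With a rate of first power in the partner, held at its charge, Saturday's 3.1 h is worth Monday's 0.620 h, where Monday reads 13.4% of the substrate. But in Saturday's run the coupling partner, the limiting reagent at 16.0% of the substrate, falls as it reacts, and the first power is my assumption, so I take that share as a rough mark and not as a bound.

The forecast gives an order of 1.13 (1.04 to 1.28) and 9.2% (8% to 10.8%), lower than my mark. Its choice is: a little impurity takes part of the catalyst at once. Of the other path it says, "A follow-on reaction of product would not produce this".

    catalyst + substrate ⇌ catalyst-substrate complex, settled at all times (22.00 L mol⁻¹)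
    catalyst-substrate complex + coupling partner ⇌ ternary complex, settled at all times (17.50 L mol⁻¹)
    ternary complex → target + catalyst (209.9 h⁻¹)
    target + coupling partner → side product (3.341 L mol⁻¹ h⁻¹)

The flask gives an order of 1.0, 13.3% for Saturday's run, and this choice: the product reacts on with the second partner. At two percent turned, Tuesday's rate of 0.018 M h⁻¹ over Monday's 0.037 M h⁻¹ is 0.486, close to the zero. To make target equal to a quarter of the substrate charged, Monday's run takes 1.34 h and Tuesday's 3.68 h, so the clock ratio there is 0.364, lower than that rate ratio. Saturday's share stands close to Monday's reading of 13.4%, which puts Saturday's clock ratio near 0.200.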